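**Plan**

1. Numbering (hydroazulene): C1 (OAc), C2, C3 (carbinol), C3a, C4 (aroyloxy), C5, C6=C7, C8, C8a (angular CH3); ring A is the five-membered ring, ring B the seven-membered ring.
2. Retrosynthesis: remove the acetate, the aryl ester and the isopropyl group (C3 becomes a ketone, C1 a ketone masked as a 1,3-dithiane), then cut C1–C2 and C3a–C8a in one stroke, which opens both rings to a linear chain.
3. Enabling feature: in ring A, C2–C3–C3a with oxygen on C3 is a 2-oxyallyl unit and C8a–C1 is an electron-rich alkene (ketene dithioacetal). The C4 oxygen next to C3a is an epoxide oxygen, and the cis C6=C7 alkene of ring B folds the chain.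
4. Forward: Z-selective Wittig, alkyne–allyl coupling, ester to ketene dithioacetal, enone, asymmetric epoxidation, enol silane; a (3+2) cascade then closes ring B and ring A in one flask. Isopropyl addition, aroylation, dithiane to ketone, directed reduction, acetylation and deallylation finish the route.
5. Stereochemistry: the catalytic epoxidation sets C4 and, by inversion in the cascade, C3a. C8a follows from a chair-like transition state (trans fusion), C3 from attack anti to the angular methyl, and C1 from hydride delivery by the C3 hydroxyl.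

Key step: step 10

Remark: (S)-BINOL is written in step 8 on the assumption that the usual facial sense of this epoxidation for (E)-alkyl enones holds (otherwise the antipode is used); 1 and 7 are racemic because their stereocentres are erased in steps 5 and 7.

**Route**

Step 1
Reactants: 1 methyl 4-bromo-2-methylbutanoate
Product: 2 (4-methoxy-3-methyl-4-oxobutyl)triphenylphosphonium bromide
Conditions: PPh3, MeCN, reflux
Reagents that add atoms: triphenylphosphine, c1ccc(cc1)P(c1ccccc1)c1ccccc1
Why: SN2 quaternisation of the primary bromide by the phosphine (phosphonium salt formation) should proceed without touching the ester.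

Step 2
Reactants: 2 (4-methoxy-3-methyl-4-oxobutyl)triphenylphosphonium bromide; 3 1-[(tert-butyldimethylsilyl)oxy]propan-2-one
Product: 5 methyl (4Z)-6-[(tert-butyldimethylsilyl)oxy]-2,5-dimethylhex-4-enoate, via phosphorus ylide 4 (not isolated)
Conditions: NaN(SiMe3)2, THF, −78 °C; then 3, −78 °C → rt
Reagents that add atoms: none
Why: Wittig olefination of an α-silyloxy ketone with a non-stabilised ylide is expected to give the (Z)-trisubstituted allylic ether (silyloxymethyl cis to the chain), which later becomes the cis alkene of ring B.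

Step 3
Reactants: 5 methyl (4Z)-6-[(tert-butyldimethylsilyl)oxy]-2,5-dimethylhex-4-enoate
Product: 6 methyl (4Z)-6-bromo-2,5-dimethylhex-4-enoate
Conditions: Ph3PBr2, CH2Cl2, 0 °C → rt
Reagents that add atoms: dibromotriphenylphosphorane, BrP(Br)(c1ccccc1)(c1ccccc1)c1ccccc1
Why: Appel-type direct conversion of a silyl ether into a bromide (alkoxyphosphonium ion, then SN2 by bromide at the primary carbon) should spare the ester and keep the alkene geometry.

Step 4
Reactants: 6 methyl (4Z)-6-bromo-2,5-dimethylhex-4-enoate; 7 but-3-yn-2-ol (racemic)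
Product: 8 methyl (4Z)-9-hydroxy-2,5-dimethyldec-4-en-7-ynoate
Conditions: CuI (cat.), K2CO3, Bu4NI (cat.), DMF, rt
Reagents that add atoms: none
Why: CuI-mediated coupling of a terminal alkyne with an allylic bromide should give the skipped enyne by substitution at the primary carbon, with retention of the (Z)-alkene.

Step 5
Reactants: 8 methyl (4Z)-9-hydroxy-2,5-dimethyldec-4-en-7-ynoate
Product: 9 (6Z)-9-(1,3-dithian-2-ylidene)-6-methyldec-6-en-3-yn-2-ol
Conditions: AlMe3, HS(CH2)3SH, CH2Cl2, 0 °C → rt; aq. NaOH work-up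
Reagents that add atoms: propane-1,3-dithiol, SCCCS
Why: the aluminium-thiolate-mediated conversion of an ester into a ketene dithioacetal should turn the ester into the π-nucleophile and masked C1 carbonyl needed in step 10 and erases the α-stereocentre.

Step 6
Reactants: 9 (6Z)-9-(1,3-dithian-2-ylidene)-6-methyldec-6-en-3-yn-2-ol
Product: 10 (3E,6Z)-9-(1,3-dithian-2-ylidene)-6-methyldeca-3,6-dien-2-ol
Conditions: LiAlH4, THF, 0 °C → rt
Reagents that add atoms: none
Why: hydroxyl-directed trans-hydroalumination of the propargylic alcohol should give the (E)-allylic alcohol and leave the isolated alkene and the ketene dithioacetal untouched.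

Step 7
Reactants: 10 (3E,6Z)-9-(1,3-dithian-2-ylidene)-6-methyldeca-3,6-dien-2-ol
Product: 11 (3E,6Z)-9-(1,3-dithian-2-ylidene)-6-methyldeca-3,6-dien-2-one
Conditions: MnO2, CH2Cl2, rt
Reagents that add atoms: none
Why: allylic oxidation with MnO2 should give the (E)-enone without oxidising sulfur or moving the skipped alkene.

Step 8
Reactants: 11 (3E,6Z)-9-(1,3-dithian-2-ylidene)-6-methyldeca-3,6-dien-2-one
Product: 12 1-[(2R,3S)-3-[(2Z)-5-(1,3-dithian-2-ylidene)-2-methylhex-2-en-1-yl]oxiran-2-yl]ethan-1-one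
Conditions: La(OiPr)3 (5 mol %), (S)-BINOL (5 mol %), Ph3As=O (5 mol %), tBuOOH, 4 Å MS, THF, rt
Reagents that add atoms: tert-butyl hydroperoxide, CC(C)(C)OO
Why: catalytic asymmetric nucleophilic (Weitz–Scheffer-type) epoxidation attacks only the electron-poor enone C=C, not the electron-rich alkene or the sulfur atoms, and the chiral ligand sets both oxirane centres (2R,3S) of the trans epoxide.

Step 9
Reactants: 12 1-[(2R,3S)-3-[(2Z)-5-(1,3-dithian-2-ylidene)-2-methylhex-2-en-1-yl]oxiran-2-yl]ethan-1-one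
Product: 13 triethyl({1-[(2R,3S)-3-[(2Z)-5-(1,3-dithian-2-ylidene)-2-methylhex-2-en-1-yl]oxiran-2-yl]ethenyl}oxy)silane
Conditions: Et3SiOTf, Et3N, CH2Cl2, −78 °C; pentane filtration
Reagents that add atoms: triethylsilyl trifluoromethanesulfonate, CC[Si](CC)(CC)OS(=O)(=O)C(F)(F)F
Why: soft enolisation (silyl triflate and amine) of the methyl ketone, which can enolise only towards CH3, should give the 2-silyloxy vinyl epoxide.

Step 10
Reactants: 13 triethyl({1-[(2R,3S)-3-[(2Z)-5-(1,3-dithian-2-ylidene)-2-methylhex-2-en-1-yl]oxiran-2-yl]ethenyl}oxy)silane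
Product: 15 (3aS,4S,8aR)-6,8a-dimethyl-4-[(triethylsilyl)oxy]-3a,4,5,8-tetrahydro-2H-spiro[azulene-1,2'-[1,3]dithian]-3(8aH)-one, via dithianylium triflate 14 (not isolated)
Conditions: Et3SiOTf (15 mol %), 2,6-di-tert-butyl-4-methylpyridine (5 mol %), CH2Cl2 (0.01 M), −78 → −40 °C; Et3N quench
Reagents that add atoms: none
Why: Proposed new method: the silyl triflate silylates the epoxide oxygen, the C–O bond at the oxirane carbon next to the enol silane is loosened (2-silyloxyallyl cation character), the β-carbon of the ketene dithioacetal attacks this carbon from the rear to give dithianylium ion 14, and the CH2 terminus of the enol silane then captures the cationic carbon with release of the silyl triflate; the closest known reaction types are the silyl-triflate-catalysed (4+3) cycloaddition of epoxy enol silanes with dienes and the (3+2) cyclopentanone annulation of 2-silyloxyallyl cations with vinyl sulfides and enol ethers. Ring B closes first in a 7-endo epoxide opening pre-organised by the (Z)-alkene of the tether, and ring A follows in a 5-(enolendo)-exo-trig Mukaiyama-type addition to the dithianylium carbon. C3a is set by inversion at the attacked oxirane carbon and C4 keeps the configuration of the epoxide, so both come from step 8. C8a is set in a chair-like cycloheptene transition state that places the 2-silyloxyallyl group and the bulky dithianylidene carbon equatorial and the methyl group axial, which gives the trans ring fusion. The step needs chemoselectivity for the ketene dithioacetal over the ring-B alkene, which should follow from its far higher π-nucleophilicity and from the fact that the ring-B alkene cannot reach the rear side of the oxirane carbon through a five-membered ring. It also needs regioselectivity for the oxirane carbon activated by the enol silane (allylic stabilisation), and the hindered pyridine suppresses protonation of the ketene dithioacetal.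

Step 11
Reactants: 15 (3aS,4S,8aR)-6,8a-dimethyl-4-[(triethylsilyl)oxy]-3a,4,5,8-tetrahydro-2H-spiro[azulene-1,2'-[1,3]dithian]-3(8aH)-one
Product: 17 (3R,3aS,4S,8aR)-6,8a-dimethyl-3-(propan-2-yl)-2,3,3a,4,5,8-hexahydro-8aH-spiro[azulene-1,2'-[1,3]dithiane]-3,4-diol, via triethylsilyl ether 16 (not isolated)
Conditions: iPrMgCl, CeCl3, THF, −78 → 0 °C; aq. NH4Cl; then Bu4NF, THF, 0 °C
Reagents that add atoms: isopropylmagnesium chloride, CC(C)[Mg]Cl
Why: CeCl3-mediated Grignard 1,2-addition suppresses enolisation and β-elimination and should occur on the face anti to the axial angular methyl (the spiro-dithiane shields both faces equally), setting C3 with the hydroxyl cis to that methyl; fluoride then cleaves the silyl ether.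

Step 12
Reactants: 17 (3R,3aS,4S,8aR)-6,8a-dimethyl-3-(propan-2-yl)-2,3,3a,4,5,8-hexahydro-8aH-spiro[azulene-1,2'-[1,3]dithiane]-3,4-diol; 18 4-(prop-2-en-1-yloxy)benzoic acid
Product: 19 (3R,3aS,4S,8aR)-3-hydroxy-6,8a-dimethyl-3-(propan-2-yl)-2,3,3a,4,5,8-hexahydro-8aH-spiro[azulene-1,2'-[1,3]dithian]-4-yl 4-(prop-2-en-1-yloxy)benzoate
Conditions: DCC, DMAP, CH2Cl2, rt
Reagents that add atoms: none
Why: Steglich esterification should acylate the secondary C4 hydroxyl selectively, because the tertiary C3 hydroxyl is too hindered.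

Step 13
Reactants: 19 (3R,3aS,4S,8aR)-3-hydroxy-6,8a-dimethyl-3-(propan-2-yl)-2,3,3a,4,5,8-hexahydro-8aH-spiro[azulene-1,2'-[1,3]dithian]-4-yl 4-(prop-2-en-1-yloxy)benzoate
Product: 20 (3R,3aS,4S,8aR)-3-hydroxy-6,8a-dimethyl-1-oxo-3-(propan-2-yl)-1,2,3,3a,4,5,8,8a-octahydroazulen-4-yl 4-(prop-2-en-1-yloxy)benzoate
Conditions: MeI, CaCO3, MeCN/H2O, 45 °C
Reagents that add atoms: water, O
Why: alkylative hydrolysis of the 1,3-dithiane (S-methylation, then hydrolysis) under carbonate buffering should unmask the C1 ketone without electrophilic reagents that could attack the ring-B alkene or dehydrate the β-hydroxy ketone.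

Step 14
Reactants: 20 (3R,3aS,4S,8aR)-3-hydroxy-6,8a-dimethyl-1-oxo-3-(propan-2-yl)-1,2,3,3a,4,5,8,8a-octahydroazulen-4-yl 4-(prop-2-en-1-yloxy)benzoate
Product: 21 (1S,3R,3aS,4S,8aR)-1,3-dihydroxy-6,8a-dimethyl-3-(propan-2-yl)-1,2,3,3a,4,5,8,8a-octahydroazulen-4-yl 4-(prop-2-en-1-yloxy)benzoate
Conditions: Me4NBH(OAc)3, MeCN/AcOH, −30 °C → rt
Reagents that add atoms: none
Why: Evans–Saksena hydroxyl-directed reduction, in which the C3 hydroxyl binds the borohydride and delivers hydride to the face of the C1 ketone on which it sits, should give the 1,3-trans diol, i.e. the C1 hydroxyl trans to the angular methyl.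

Step 15
Reactants: 21 (1S,3R,3aS,4S,8aR)-1,3-dihydroxy-6,8a-dimethyl-3-(propan-2-yl)-1,2,3,3a,4,5,8,8a-octahydroazulen-4-yl 4-(prop-2-en-1-yloxy)benzoate
Product: 22 (1S,3R,3aS,4S,8aR)-1-(acetyloxy)-3-hydroxy-6,8a-dimethyl-3-(propan-2-yl)-1,2,3,3a,4,5,8,8a-octahydroazulen-4-yl 4-(prop-2-en-1-yloxy)benzoate
Conditions: Ac2O, pyridine, DMAP (cat.), CH2Cl2, 0 °C → rt
Reagents that add atoms: acetic anhydride, CC(=O)OC(C)=O
Why: acetylation of the secondary alcohol should be selective because the tertiary alcohol is too hindered to react under these conditions.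

Step 16
Reactants: 22 (1S,3R,3aS,4S,8aR)-1-(acetyloxy)-3-hydroxy-6,8a-dimethyl-3-(propan-2-yl)-1,2,3,3a,4,5,8,8a-octahydroazulen-4-yl 4-(prop-2-en-1-yloxy)benzoate
Product: 23 (1S,3R,3aS,4S,8aR)-1-(acetyloxy)-3-hydroxy-6,8a-dimethyl-3-(propan-2-yl)-1,2,3,3a,4,5,8,8a-octahydroazulen-4-yl 4-hydroxybenzoate
Conditions: Pd(PPh3)4 (5 mol %), morpholine, THF, rt
Reagents that add atoms: none
Why: deallylation catalysed by zerovalent palladium (Tsuji–Trost transfer of the allyl group to morpholine) should free the phenol without touching the two esters, the tertiary alcohol or the alkene.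

**Compound list**

1 | methyl 4-bromo-2-methylbutanoate (racemic) | COC(=O)C(C)CCBr | starting material
2 | (4-methoxy-3-methyl-4-oxobutyl)triphenylphosphonium bromide | COC(=O)C(C)CC[P+](c1ccccc1)(c1ccccc1)c1ccccc1.[Br-] | intermediate
3 | 1-[(tert-butyldimethylsilyl)oxy]propan-2-one | CC(=O)CO[Si](C)(C)C(C)(C)C | starting material
4 | methyl 2-methyl-4-(triphenyl-λ5-phosphanylidene)butanoate (ylide, formed in the flask) | COC(=O)C(C)CC=P(c1ccccc1)(c1ccccc1)c1ccccc1 | intermediate
5 | methyl (4Z)-6-[(tert-butyldimethylsilyl)oxy]-2,5-dimethylhex-4-enoate | COC(=O)C(C)C/C=C(/C)CO[Si](C)(C)C(C)(C)C | intermediate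
6 | methyl (4Z)-6-bromo-2,5-dimethylhex-4-enoate | COC(=O)C(C)C/C=C(/C)CBr | intermediate
7 | but-3-yn-2-ol (racemic) | CC(O)C#C | starting material
8 | methyl (4Z)-9-hydroxy-2,5-dimethyldec-4-en-7-ynoate | COC(=O)C(C)C/C=C(/C)CC#CC(C)O | intermediate
9 | (6Z)-9-(1,3-dithian-2-ylidene)-6-methyldec-6-en-3-yn-2-ol | CC(=C1SCCCS1)C/C=C(/C)CC#CC(C)O | intermediate
10 | (3E,6Z)-9-(1,3-dithian-2-ylidene)-6-methyldeca-3,6-dien-2-ol | CC(=C1SCCCS1)C/C=C(/C)C/C=C/C(C)O | intermediate
11 | (3E,6Z)-9-(1,3-dithian-2-ylidene)-6-methyldeca-3,6-dien-2-one | CC(=C1SCCCS1)C/C=C(/C)C/C=C/C(C)=O | intermediate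
12 | 1-[(2R,3S)-3-[(2Z)-5-(1,3-dithian-2-ylidene)-2-methylhex-2-en-1-yl]oxiran-2-yl]ethan-1-one | CC(=O)[C@@H]1O[C@H]1C/C(C)=C\CC(C)=C2SCCCS2 | intermediate
13 | triethyl({1-[(2R,3S)-3-[(2Z)-5-(1,3-dithian-2-ylidene)-2-methylhex-2-en-1-yl]oxiran-2-yl]ethenyl}oxy)silane | C=C(O[Si](CC)(CC)CC)[C@@H]1O[C@H]1C/C(C)=C\CC(C)=C2SCCCS2 | intermediate
14 | 2-[1,4-dimethyl-6-[(triethylsilyl)oxy]-7-{1-[(triethylsilyl)oxy]ethenyl}cyclohept-3-en-1-yl]-5,6-dihydro-4H-1,3-dithiin-1-ium trifluoromethanesulfonate (ring B closed; configuration as in 15; formed in the flask) | C=C(O[Si](CC)(CC)CC)[C@@H]1[C@@H](O[Si](CC)(CC)CC)CC(C)=CC[C@@]1(C)C1=[S+]CCCS1.[O-]S(=O)(=O)C(F)(F)F | intermediate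
15 | (3aS,4S,8aR)-6,8a-dimethyl-4-[(triethylsilyl)oxy]-3a,4,5,8-tetrahydro-2H-spiro[azulene-1,2'-[1,3]dithian]-3(8aH)-one (trans-fused) | S1CCCSC12CC(=O)[C@@H]3[C@@H](O[Si](CC)(CC)CC)CC(C)=CC[C@@]23C | intermediate
16 | (3R,3aS,4S,8aR)-6,8a-dimethyl-3-(propan-2-yl)-4-[(triethylsilyl)oxy]-2,3,3a,4,5,8-hexahydro-8aH-spiro[azulene-1,2'-[1,3]dithian]-3-ol (formed in the flask) | S1CCCSC12C[C@@](O)(C(C)C)[C@@H]3[C@@H](O[Si](CC)(CC)CC)CC(C)=CC[C@@]23C | intermediate
17 | (3R,3aS,4S,8aR)-6,8a-dimethyl-3-(propan-2-yl)-2,3,3a,4,5,8-hexahydro-8aH-spiro[azulene-1,2'-[1,3]dithiane]-3,4-diol | S1CCCSC12C[C@@](O)(C(C)C)[C@@H]3[C@@H](O)CC(C)=CC[C@@]23C | intermediate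
18 | 4-(prop-2-en-1-yloxy)benzoic acid | OC(=O)c1ccc(OCC=C)cc1 | starting material
19 | (3R,3aS,4S,8aR)-3-hydroxy-6,8a-dimethyl-3-(propan-2-yl)-2,3,3a,4,5,8-hexahydro-8aH-spiro[azulene-1,2'-[1,3]dithian]-4-yl 4-(prop-2-en-1-yloxy)benzoate | S1CCCSC12C[C@@](O)(C(C)C)[C@@H]3[C@@H](OC(=O)c4ccc(OCC=C)cc4)CC(C)=CC[C@@]23C | intermediate
20 | (3R,3aS,4S,8aR)-3-hydroxy-6,8a-dimethyl-1-oxo-3-(propan-2-yl)-1,2,3,3a,4,5,8,8a-octahydroazulen-4-yl 4-(prop-2-en-1-yloxy)benzoate | O=C1C[C@@](O)(C(C)C)[C@@H]2[C@@H](OC(=O)c3ccc(OCC=C)cc3)CC(C)=CC[C@@]12C | intermediate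
21 | (1S,3R,3aS,4S,8aR)-1,3-dihydroxy-6,8a-dimethyl-3-(propan-2-yl)-1,2,3,3a,4,5,8,8a-octahydroazulen-4-yl 4-(prop-2-en-1-yloxy)benzoate | O[C@H]1C[C@@](O)(C(C)C)[C@@H]2[C@@H](OC(=O)c3ccc(OCC=C)cc3)CC(C)=CC[C@@]12C | intermediate
22 | (1S,3R,3aS,4S,8aR)-1-(acetyloxy)-3-hydroxy-6,8a-dimethyl-3-(propan-2-yl)-1,2,3,3a,4,5,8,8a-octahydroazulen-4-yl 4-(prop-2-en-1-yloxy)benzoate | CC(=O)O[C@H]1C[C@@](O)(C(C)C)[C@@H]2[C@@H](OC(=O)c3ccc(OCC=C)cc3)CC(C)=CC[C@@]12C | intermediate
23 | (1S,3R,3aS,4S,8aR)-1-(acetyloxy)-3-hydroxy-6,8a-dimethyl-3-(propan-2-yl)-1,2,3,3a,4,5,8,8a-octahydroazulen-4-yl 4-hydroxybenzoate | CC(=O)O[C@H]1C[C@@](O)(C(C)C)[C@@H]2[C@@H](OC(=O)c3ccc(O)cc3)CC(C)=CC[C@@]12C | target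

**Count and risks**

Total step count: 16. Longest linear sequence: 16 steps (from 1).

Steps most likely to fail:

1. Step 10 (Proposed new method). What may go wrong: the silylated epoxide may rearrange by hydride shift before it is captured, the ketene dithioacetal may be protonated and oligomerise, or ring B may close with poor control of the ring fusion. Fallback with known reaction types, setting out from 12 and coming back at 15: 12 is opened reductively at the oxirane carbon next to the carbonyl with Me2CuLi (Et2O, −78 °C) and the resulting enolate and alkoxide are silylated with Et3SiCl/Et3N to give the bis-silyl (Z)-enol ether F1. Constant-current anodic oxidation of F1 (reticulated vitreous carbon anode, Pt cathode, Et4NOTs, MeOH/THF, 2,6-lutidine) is an anodic olefin coupling of a ketene dithioacetal with an enol ether; it should join the two electron-rich alkenes at C3a–C8a, close ring B and trap the sulfur-bearing carbon with methanol, giving the methyl ketone F2, whose acetyl-bearing centre can be equilibrated to the trans arrangement. Kinetic enol silylation (LiN(iPr)2, Et3SiCl, THF, −78 °C) gives the enol silane F3, and catalytic Et3SiOTf (CH2Cl2, −78 °C) ionises the methoxy dithiane to the dithianylium ion, which the enol silane captures in a Mukaiyama-type closure of ring A to give 15.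

2. Step 11. What may go wrong: enolisation of the hindered ketone, reduction by β-hydride transfer from the isopropyl reagent, ring-opening β-elimination of a thiolate, or low facial selectivity. Fallback, setting out from 15 and coming back at 16: the isopropyl group is installed in two stages. Isopropenylmagnesium bromide with CeCl3 (THF, −78 °C), a smaller sp2 nucleophile without β-hydrogens, should add to give the allylic tertiary alcohol F4. Diimide (potassium azodicarboxylate, AcOH, MeOH) then saturates the 1,1-disubstituted alkene selectively over the trisubstituted ring-B alkene to give 16, which is desilylated as in step 11.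

3. Step 14. What may go wrong: slow ligand exchange at the hindered tertiary hydroxyl, so that undirected reduction competes and the C1 configuration is not controlled, or acid-promoted dehydration of the β-hydroxy ketone. Fallback, setting out from 20 and coming back at 22: the opposite C1 epimer is made on purpose and inverted. Chelation-controlled Narasaka–Prasad reduction (Et2BOMe, NaBH4, THF/MeOH, −78 °C), with external hydride attack anti to the angular methyl, should give the cis-1,3-diol F5. Mitsunobu reaction with acetic acid (PPh3, diisopropyl azodicarboxylate, toluene) then inverts C1 and installs the acetate in one operation to give 22, so step 15 is not needed.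

**Further compounds**

F1 | step 10 | triethyl{[(2Z,4S,6Z)-9-(1,3-dithian-2-ylidene)-6-methyl-4-[(triethylsilyl)oxy]deca-2,6-dien-2-yl]oxy}silane | C/C(O[Si](CC)(CC)CC)=C/[C@@H](O[Si](CC)(CC)CC)C/C(C)=C\CC(C)=C1SCCCS1
F2 | step 10 | 1-[(1S,2R,7S)-2-(2-methoxy-1,3-dithian-2-yl)-2,5-dimethyl-7-[(triethylsilyl)oxy]cyclohept-4-en-1-yl]ethan-1-one | CC(=O)[C@@H]1[C@@H](O[Si](CC)(CC)CC)CC(C)=CC[C@@]1(C)C1(OC)SCCCS1
F3 | step 10 | triethyl({1-[(1S,2R,7S)-2-(2-methoxy-1,3-dithian-2-yl)-2,5-dimethyl-7-[(triethylsilyl)oxy]cyclohept-4-en-1-yl]ethenyl}oxy)silane | C=C(O[Si](CC)(CC)CC)[C@@H]1[C@@H](O[Si](CC)(CC)CC)CC(C)=CC[C@@]1(C)C1(OC)SCCCS1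
F4 | step 11 | (3aS,4S,8aR)-6,8a-dimethyl-3-(prop-1-en-2-yl)-4-[(triethylsilyl)oxy]-2,3,3a,4,5,8-hexahydro-8aH-spiro[azulene-1,2'-[1,3]dithian]-3-ol (C3 arranged as in 16) | S1CCCSC12C[C@@](O)(C(C)=C)[C@@H]3[C@@H](O[Si](CC)(CC)CC)CC(C)=CC[C@@]23C
F5 | step 14 | (1R,3R,3aS,4S,8aR)-1,3-dihydroxy-6,8a-dimethyl-3-(propan-2-yl)-1,2,3,3a,4,5,8,8a-octahydroazulen-4-yl 4-(prop-2-en-1-yloxy)benzoate | O[C@@H]1C[C@@](O)(C(C)C)[C@@H]2[C@@H](OC(=O)c3ccc(OCC=C)cc3)CC(C)=CC[C@@]12C
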